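**Plan**

1. Numbering (cembranolide): C1 is the ring CH bearing lactone carbon C15 (C16 carbonyl, C17 exo-methylene); C3=C4 and C7=C8 are the E olefins with methyls on C4 and C8; C11 is CHCl, C12 is C(OH)CH3, C14 is CH–O. Enabling feature: in the 14-membered ring, C9 and C10 form an ethylene bridge between olefinic C8 and C11, so C11(=O)–C10–C9 is a ketone homoenolate and can be stored as a C11 cyclopropanol whose two methylenes are C9 and C10.
2. Cuts, last to first: C11–Cl (chloride opening of the 11,12-epoxide); C15=C17 (Mannich methylenation); the epoxide (from the C11 ketone); C8–C9 (closure of the 14-membered ring by palladium homoenolate coupling of the C11 cyclopropanol with the C8 alkenyl iodide); C8–I (from a C7≡C8 alkyne); the lactone carbonyl (from a vinyl group); C1–C14 (allylboration); the cyclopropane (ester plus EtMgBr).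
3. Forward order of rings: cyclopropane (step 5), γ-lactone on the open chain (step 19), 14-membered carbocycle (step 21), epoxide (step 24), which the last step opens.
4. Stereochemistry: C12 from (S)-lactic acid (dioxolanone alkylation with retention); C14 and C1 from a chiral phosphoric acid catalysed anti-allylboration with an (E)-allylboronate; C11 from an oxazaborolidine reduction followed by double inversion (epoxide closure, chloride opening); C3=C4 from an enol phosphate–cuprate coupling; C7=C8 from syn-hydrozirconation–iodination.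

Key step: step 21

Remark on the chemistry: the (R) enantiomer of the phosphoric acid catalyst is assumed to deliver the allyl group to the Re face of the C14 aldehyde, as with simple aldehydes; should the sense be opposite, the (S) catalyst would be used.

**Route**

Step 1
Reactants: 1 (S)-lactic acid; 2 pivalaldehyde
Product: 3 (2S,5S)-2-tert-butyl-5-methyl-1,3-dioxolan-4-one
Conditions: TsOH·H2O (cat.), H2SO4 (cat.), pentane, reflux, Dean–Stark; crystallisation from pentane/Et2O, −78 °C
Reagents that add atoms: none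
Why: Acid-catalysed acetalisation with azeotropic removal of water (first stage of the self-regeneration-of-stereocentres sequence) should favour the cis dioxolanone, low-temperature crystallisation should remove the trans isomer, and C5 keeps the lactic acid configuration.

Step 2
Reactants: 3 (2S,5S)-2-tert-butyl-5-methyl-1,3-dioxolan-4-one; 4 prenyl bromide
Product: 5 (2S,5R)-2-tert-butyl-5-methyl-5-(3-methylbut-2-en-1-yl)-1,3-dioxolan-4-one
Conditions: LiN(i-Pr)2, THF, −78 °C; then 4, −78 → −30 °C
Reagents that add atoms: none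
Why: Enolate alkylation should occur anti to the tert-butyl group of the remaining acetal centre, so prenyl replaces the former C–H with overall retention and fixes C12 as R; a trisubstituted olefin is chosen as latent aldehyde because it does not exchange into the titanacyclopropane of step 5.

Step 3
Reactants: 5 (2S,5R)-2-tert-butyl-5-methyl-5-(3-methylbut-2-en-1-yl)-1,3-dioxolan-4-one
Product: 6 methyl (2R)-2-hydroxy-2,5-dimethylhex-4-enoate
Conditions: NaOMe (0.1 equiv), MeOH, 0 °C → rt
Reagents that add atoms: methanol, CO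
Why: Methoxide-catalysed transesterification at the acylal carbonyl releases a hemiacetal that collapses to pivalaldehyde and the tertiary α-hydroxy ester, with no bond to C12 broken.

Step 4
Reactants: 6 methyl (2R)-2-hydroxy-2,5-dimethylhex-4-enoate
Product: 7 methyl (2R)-2,5-dimethyl-2-(triethylsilyloxy)hex-4-enoate
Conditions: Et3SiOTf, 2,6-lutidine, CH2Cl2, 0 °C → rt
Reagents that add atoms: triethylsilyl trifluoromethanesulfonate, CC[Si](CC)(CC)OS(=O)(=O)C(F)(F)F
Why: Silyl triflate with lutidine is the standard silylation for hindered tertiary alcohols, and the TES ether masks the C12 hydroxyl until step 24.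

Step 5
Reactants: 7 methyl (2R)-2,5-dimethyl-2-(triethylsilyloxy)hex-4-enoate
Product: 8 1-[(2R)-5-methyl-2-(triethylsilyloxy)hex-4-en-2-yl]cyclopropan-1-ol
Conditions: EtMgBr (3 equiv, slow addition), Ti(OiPr)4 (0.3 equiv), THF, 0 °C → rt
Reagents that add atoms: ethylmagnesium bromide, CC[Mg]Br
Why: Kulinkovich cyclopropanation, in which the titanacyclopropane from Ti(OiPr)4 and EtMgBr adds twice to the ester carbonyl, should turn C11 into a cyclopropanol whose methylenes are the future C9 and C10; α-alkoxy esters are good substrates and the trisubstituted olefin is inert.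

Step 6
Reactants: 8 1-[(2R)-5-methyl-2-(triethylsilyloxy)hex-4-en-2-yl]cyclopropan-1-ol
Product: 9 (2R)-5-methyl-2-(triethylsilyloxy)-2-[1-(trimethylsilyloxy)cyclopropyl]hex-4-ene
Conditions: Me3SiCl, imidazole, DMF, 0 °C → rt
Reagents that add atoms: chlorotrimethylsilane, C[Si](C)(C)Cl
Why: Silylation gives a TMS ether that keeps the cyclopropanol from forming a five-membered lactol with the C14 aldehyde and from oxidative ring opening in step 19, yet is more labile than the tertiary TES ether.

Step 7
Reactants: 9 (2R)-5-methyl-2-(triethylsilyloxy)-2-[1-(trimethylsilyloxy)cyclopropyl]hex-4-ene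
Product: 11 (3R)-3-(triethylsilyloxy)-3-[1-(trimethylsilyloxy)cyclopropyl]butanal, via ozonide 10 (not isolated)
Conditions: O3, CH2Cl2, −78 °C; then PPh3, −78 °C → rt
Reagents that add atoms: ozone, [O-][O+]=O
Why: Ozonolysis (Criegee mechanism) of the only olefin with reductive work-up should give the C14 aldehyde and acetone, the silyl ethers and the cyclopropane being inert.

Step 8
Reactants: 12 methyl acetoacetate; 13 1-bromo-2-butyne
Product: 14 methyl 3-oxooct-6-ynoate
Conditions: LiN(i-Pr)2 (2.1 equiv), THF, 0 °C; then 13, 0 °C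
Reagents that add atoms: none
Why: γ-Alkylation of the acetoacetate dianion, whose more basic terminal carbon attacks the propargylic bromide by SN2, joins C5 to C6.

Step 9
Reactants: 14 methyl 3-oxooct-6-ynoate
Product: 15 methyl (2Z)-3-(diethoxyphosphoryloxy)oct-2-en-6-ynoate
Conditions: NaH, Et2O, 0 °C; ClP(O)(OEt)2
Reagents that add atoms: diethyl chlorophosphate, CCOP(=O)(Cl)OCC
Why: O-Phosphorylation of the sodium-chelated β-keto ester enolate should give the Z enol phosphate, because the chelate holds the ester and enolate oxygens cis.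

Step 10
Reactants: 15 methyl (2Z)-3-(diethoxyphosphoryloxy)oct-2-en-6-ynoate
Product: 16 methyl (2E)-3-methyloct-2-en-6-ynoate
Conditions: Me2CuLi (from CuI and MeLi), Et2O, −78 → −45 °C
Reagents that add atoms: lithium dimethylcuprate, [Li+].C[Cu-]C
Why: Cuprate addition–elimination on the β-phosphoryloxy enoate replaces phosphate by methyl with retention, setting the E C3=C4 olefin with its C4 methyl; the internal alkyne does not react at this temperature.

Step 11
Reactants: 16 methyl (2E)-3-methyloct-2-en-6-ynoate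
Product: 17 (2E)-3-methyloct-2-en-6-yn-1-ol
Conditions: i-Bu2AlH (2.2 equiv), CH2Cl2, −78 °C
Reagents that add atoms: none
Why: 1,2-Reduction of the enoate by the aluminium hydride gives the allylic alcohol without hydroalumination of the internal alkyne at −78 °C.

Step 12
Reactants: 17 (2E)-3-methyloct-2-en-6-yn-1-ol
Product: 18 (2E)-1-bromo-3-methyloct-2-en-6-yne
Conditions: CBr4, PPh3, CH2Cl2, 0 °C
Reagents that add atoms: carbon tetrabromide, BrC(Br)(Br)Br
Why: The Appel reaction brominates the primary allylic alcohol under neutral SN2 conditions without allylic transposition.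

Step 13
Reactants: 18 (2E)-1-bromo-3-methyloct-2-en-6-yne
Product: 19 (4E)-5-methyldec-4-ene-1,8-diyne
Conditions: HC≡CMgBr (2 equiv), CuBr·SMe2 (10 mol %), THF, 0 °C → rt
Reagents that add atoms: ethynylmagnesium bromide, C#C[Mg]Br
Why: Copper-catalysed SN2 coupling of the alkynyl Grignard reagent at the primary allylic carbon (γ-attack would create a quaternary centre) gives the skipped enyne carrying C1 and C15.

Step 14
Reactants: 19 (4E)-5-methyldec-4-ene-1,8-diyne
Product: 20 2-[(1E,4E)-5-methyldeca-1,4-dien-8-yn-1-yl]-4,4,5,5-tetramethyl-1,3,2-dioxaborolane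
Conditions: pinacolborane (1.1 equiv), Cy2BH (10 mol %), THF, rt
Reagents that add atoms: pinacolborane, CC1(C)OBOC1(C)C
Why: Dialkylborane-catalysed syn hydroboration should take the terminal alkyne much faster than the internal one and place boron on the terminal carbon, giving the E alkenylboronate.

Step 15
Reactants: 20 2-[(1E,4E)-5-methyldeca-1,4-dien-8-yn-1-yl]-4,4,5,5-tetramethyl-1,3,2-dioxaborolane
Product: 21 2-[(2E,5E)-6-methylundeca-2,5-dien-9-yn-1-yl]-4,4,5,5-tetramethyl-1,3,2-dioxaborolane
Conditions: ICH2Cl (1.5 equiv), n-BuLi (1.3 equiv), THF, −78 °C → rt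
Reagents that add atoms: chloroiodomethane, ClCI
Why: Matteson homologation, in which LiCH2Cl made in situ adds to boron and the alkenyl group migrates with retention of the E geometry, inserts C16 and gives the (E)-γ-substituted allylboronate.

Step 16
Reactants: 11 (3R)-3-(triethylsilyloxy)-3-[1-(trimethylsilyloxy)cyclopropyl]butanal; 21 2-[(2E,5E)-6-methylundeca-2,5-dien-9-yn-1-yl]-4,4,5,5-tetramethyl-1,3,2-dioxaborolane
Product: 23 (3R,4S,6R)-3-[(2E)-3-methyloct-2-en-6-yn-1-yl]-6-(triethylsilyloxy)-6-[1-(trimethylsilyloxy)cyclopropyl]hept-1-en-4-ol, via O-boryl adduct 22 (not isolated)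
Conditions: (R)-3,3′-bis(2,4,6-triisopropylphenyl)-1,1′-binaphthyl-2,2′-diyl hydrogen phosphate (5 mol %), 4 Å MS, toluene, −30 °C; aq. NaHCO3
Reagents that add atoms: none
Why: Chiral phosphoric acid catalysed allylboration through a closed chair (Zimmerman–Traxler) transition state should give the anti C14–OH/C1 relationship from the E boronate, while the (R) catalyst directs the reagent to the Re face of the aldehyde (14S, hence 1R); the remote quaternary C12 is expected to exert little bias.

Step 17
Reactants: 23 (3R,4S,6R)-3-[(2E)-3-methyloct-2-en-6-yn-1-yl]-6-(triethylsilyloxy)-6-[1-(trimethylsilyloxy)cyclopropyl]hept-1-en-4-ol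
Product: 25 (3R,4S,6R)-3-[(2E)-3-methyloct-2-en-6-yn-1-yl]-6-(triethylsilyloxy)-6-[1-(trimethylsilyloxy)cyclopropyl]heptane-1,4-diol, via B-alkyl-9-BBN adduct 24 (not isolated)
Conditions: 9-BBN (2.5 equiv), THF, 0 °C → rt; then NaBO3·4H2O, H2O, rt
Reagents that add atoms: sodium perborate, [Na+].[O-]B1OO1
Why: Hydroboration–oxidation with 9-BBN should take the monosubstituted vinyl group far faster than the trisubstituted olefin or the internal alkyne and place the hydroxyl on the terminal carbon C16.

Step 18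
Reactants: 25 (3R,4S,6R)-3-[(2E)-3-methyloct-2-en-6-yn-1-yl]-6-(triethylsilyloxy)-6-[1-(trimethylsilyloxy)cyclopropyl]heptane-1,4-diol
Product: 27 (3R,4S,6R)-3-[(2E,6E)-7-iodo-3-methylocta-2,6-dien-1-yl]-6-(triethylsilyloxy)-6-[1-(trimethylsilyloxy)cyclopropyl]heptane-1,4-diol, via alkenylzirconocene 26 (not isolated)
Conditions: Cp2Zr(H)Cl (4.5 equiv), THF, rt → 50 °C; then I2, THF, −78 → 0 °C
Reagents that add atoms: iodine, II
Why: Hydrozirconation–iodination with Cp2Zr(H)Cl: the hydroxyls are taken up as zirconium alkoxides, syn addition to the alkyne and equilibration with excess reagent should place zirconium on C8 next to the small methyl group, and iodinolysis with retention gives the E C8 iodide.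

Step 19
Reactants: 27 (3R,4S,6R)-3-[(2E,6E)-7-iodo-3-methylocta-2,6-dien-1-yl]-6-(triethylsilyloxy)-6-[1-(trimethylsilyloxy)cyclopropyl]heptane-1,4-diol
Product: 29 (4R,5S)-4-[(2E,6E)-7-iodo-3-methylocta-2,6-dien-1-yl]-5-{(2R)-2-(triethylsilyloxy)-2-[1-(trimethylsilyloxy)cyclopropyl]propyl}oxolan-2-one, via lactol 28 (not isolated)
Conditions: Cu(MeCN)4OTf (5 mol %), 2,2′-bipyridine (5 mol %), TEMPO (5 mol %), N-methylimidazole (10 mol %), air, MeCN, rt
Reagents that add atoms: none
Why: Copper/nitroxyl aerobic oxidation is selective for the primary alcohol, the C16 aldehyde is trapped by the C14 hydroxyl as a lactol and oxidised on to the trans γ-lactone, and the non-acidic medium spares both silyl ethers.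

Step 20
Reactants: 29 (4R,5S)-4-[(2E,6E)-7-iodo-3-methylocta-2,6-dien-1-yl]-5-{(2R)-2-(triethylsilyloxy)-2-[1-(trimethylsilyloxy)cyclopropyl]propyl}oxolan-2-one
Product: 30 (4R,5S)-5-[(2R)-2-(1-hydroxycyclopropyl)-2-(triethylsilyloxy)propyl]-4-[(2E,6E)-7-iodo-3-methylocta-2,6-dien-1-yl]oxolan-2-one
Conditions: citric acid, MeOH, 0 °C → rt
Reagents that add atoms: none
Why: Mild acid methanolysis removes the TMS ether of the cyclopropanol while the hindered tertiary TES ether and the lactone survive.

Step 21
Reactants: 30 (4R,5S)-5-[(2R)-2-(1-hydroxycyclopropyl)-2-(triethylsilyloxy)propyl]-4-[(2E,6E)-7-iodo-3-methylocta-2,6-dien-1-yl]oxolan-2-one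
Product: 31 (1R,12R,14S)-11-oxo-12-(triethylsilyloxy)cembra-3E,7E-dien-16,14-olide
Conditions: Pd(OAc)2 (10 mol %), XPhos (20 mol %), Cs2CO3 (2 equiv), degassed toluene, 80 °C, syringe-pump addition of 30 (final 2 mM)
Reagents that add atoms: none
Why: Proposed new method: Pd(OAc)2 and XPhos give zerovalent palladium, which inserts into the C8–I bond to an alkenyl palladium iodide (divalent palladium); carbonate-assisted exchange binds the C11 cyclopropanol as alkoxide, strain-driven β-carbon elimination cleaves a ring bond to C11 (C9 and C10 are equivalent, so no regiochemical question arises) to give the β-keto alkyl palladium homoenolate, and C(sp2)–C(sp3) reductive elimination forms C8–C9. The closest known reaction type is the intermolecular palladium-catalysed ring-opening cross-coupling of cyclopropanols with aryl and alkenyl halides to β-substituted ketones; its use as a macrocyclisation is the untested part. The 14-membered carbocycle closes end to end by reductive elimination from a 15-membered palladacycle, run by slow addition at high dilution so that intramolecular alkoxide capture outruns oligomerisation. No stereocentre is formed, and the E geometry at C7=C8 is carried through because oxidative addition and reductive elimination are stereoretentive. The step needs reductive elimination to beat β-hydride loss from C10 (which would give the C9=C10 enone): the bulky biaryl phosphine accelerates reductive elimination, the quaternary C12 blocks enolisation of the new ketone on that side, and the trans-fused lactone with the two E trisubstituted olefins limits the conformations of the tether.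

Step 22
Reactants: 31 (1R,12R,14S)-11-oxo-12-(triethylsilyloxy)cembra-3E,7E-dien-16,14-olide
Product: 32 (1R,11S,12R,14S)-11-hydroxy-12-(triethylsilyloxy)cembra-3E,7E-dien-16,14-olide
Conditions: (R)-2-methyl-CBS-oxazaborolidine (0.5 equiv), catecholborane (2 equiv), toluene, −40 → −20 °C; MeOH, aq. NaHCO3
Reagents that add atoms: none
Why: Corey–Bakshi–Shibata reduction, with the quaternary C12 as the large and the C10 methylene as the small flank, should deliver hydride under control of the (R)-oxazaborolidine to give the 11S carbinol, and catecholborane at this temperature neither hydroborates the olefins nor reduces the lactone.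

Step 23
Reactants: 32 (1R,11S,12R,14S)-11-hydroxy-12-(triethylsilyloxy)cembra-3E,7E-dien-16,14-olide
Product: 33 (1R,11S,12R,14S)-11-(methanesulfonyloxy)-12-(triethylsilyloxy)cembra-3E,7E-dien-16,14-olide
Conditions: MeSO2Cl, Et3N, DMAP (cat.), CH2Cl2, 0 °C
Reagents that add atoms: methanesulfonyl chloride, CS(=O)(=O)Cl
Why: Mesylation through the sulfene tolerates the hindered secondary alcohol and turns C11–O into a leaving group without touching the configuration.

Step 24
Reactants: 33 (1R,11S,12R,14S)-11-(methanesulfonyloxy)-12-(triethylsilyloxy)cembra-3E,7E-dien-16,14-olide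
Product: 34 (1R,11R,12R,14S)-11,12-epoxycembra-3E,7E-dien-16,14-olide
Conditions: n-Bu4NF, THF, 0 °C → rt
Reagents that add atoms: none
Why: Fluoride cleaves the TES ether and the freed C12 alkoxide displaces the neighbouring mesylate (intramolecular Williamson reaction, 3-exo-tet) with inversion at C11, giving the trans epoxide with C12 unchanged.

Step 25
Reactants: 34 (1R,11R,12R,14S)-11,12-epoxycembra-3E,7E-dien-16,14-olide
Product: 37 (1R,11R,12R,14S)-11,12-epoxycembra-3E,7E,15(17)-trien-16,14-olide, via Mannich base 35 (not isolated), via methiodide 36 (not isolated)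
Conditions: LiN(SiMe3)2, THF, −78 °C; Me2N=CH2 I (Eschenmoser's salt), −78 °C → rt; MeI, MeOH, rt; NaHCO3, CH2Cl2/H2O
Reagents that add atoms: Eschenmoser's salt, C=[N+](C)C.[I-]
Why: Mannich reaction of the lactone enolate with the iminium salt, N-methylation and base-induced β-elimination of trimethylamine install the exo-methylene carbon C17; the lactone is the only enolisable carbonyl and the epoxide is inert to the hindered amide base at −78 °C.

Step 26
Reactants: 37 (1R,11R,12R,14S)-11,12-epoxycembra-3E,7E,15(17)-trien-16,14-olide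
Product: 38 (1R,11S,12R,14S)-11-chloro-12-hydroxycembra-3E,7E,15(17)-trien-16,14-olide
Conditions: LiCl (10 equiv), AcOH (3 equiv), THF, rt
Reagents that add atoms: lithium chloride, [Li+].[Cl-]
Why: Epoxide opening to the chlorohydrin under weakly acidic, chloride-rich conditions should be SN2-like, chloride attacking the less substituted C11 anti to the C–O bond (second inversion, C11 becomes S) while the C12–O bond and its configuration are retained.

**Compound list**

1 | (S)-lactic acid | C[C@H](O)C(=O)O | starting material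
2 | pivalaldehyde | CC(C)(C)C=O | starting material
3 | (2S,5S)-2-tert-butyl-5-methyl-1,3-dioxolan-4-one | C[C@@H]1O[C@H](C(C)(C)C)OC1=O | intermediate
4 | prenyl bromide (1-bromo-3-methylbut-2-ene) | CC(C)=CCBr | starting material
5 | (2S,5R)-2-tert-butyl-5-methyl-5-(3-methylbut-2-en-1-yl)-1,3-dioxolan-4-one | C[C@]1(CC=C(C)C)O[C@H](C(C)(C)C)OC1=O | intermediate
6 | methyl (2R)-2-hydroxy-2,5-dimethylhex-4-enoate | C[C@](CC=C(C)C)(O)C(=O)OC | intermediate
7 | methyl (2R)-2,5-dimethyl-2-(triethylsilyloxy)hex-4-enoate | C[C@](CC=C(C)C)(O[Si](CC)(CC)CC)C(=O)OC | intermediate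
8 | 1-[(2R)-5-methyl-2-(triethylsilyloxy)hex-4-en-2-yl]cyclopropan-1-ol | C[C@](CC=C(C)C)(O[Si](CC)(CC)CC)C1(O)CC1 | intermediate
9 | (2R)-5-methyl-2-(triethylsilyloxy)-2-[1-(trimethylsilyloxy)cyclopropyl]hex-4-ene | C[C@](CC=C(C)C)(O[Si](CC)(CC)CC)C1(O[Si](C)(C)C)CC1 | intermediate
10 | ozonide of 9 (3,3-dimethyl-1,2,4-trioxolane, not isolated) | C[C@](CC1OOC(C)(C)O1)(O[Si](CC)(CC)CC)C1(O[Si](C)(C)C)CC1 | intermediate
11 | (3R)-3-(triethylsilyloxy)-3-[1-(trimethylsilyloxy)cyclopropyl]butanal | C[C@](CC=O)(O[Si](CC)(CC)CC)C1(O[Si](C)(C)C)CC1 | intermediate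
12 | methyl acetoacetate | COC(=O)CC(C)=O | starting material
13 | 1-bromo-2-butyne | CC#CCBr | starting material
14 | methyl 3-oxooct-6-ynoate | COC(=O)CC(=O)CCC#CC | intermediate
15 | methyl (2Z)-3-(diethoxyphosphoryloxy)oct-2-en-6-ynoate | COC(=O)/C=C(/CCC#CC)OP(=O)(OCC)OCC | intermediate
16 | methyl (2E)-3-methyloct-2-en-6-ynoate | COC(=O)/C=C(\C)CCC#CC | intermediate
17 | (2E)-3-methyloct-2-en-6-yn-1-ol | OC/C=C(\C)CCC#CC | intermediate
18 | (2E)-1-bromo-3-methyloct-2-en-6-yne | BrC/C=C(\C)CCC#CC | intermediate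
19 | (4E)-5-methyldec-4-ene-1,8-diyne | C#CC/C=C(\C)CCC#CC | intermediate
20 | 2-[(1E,4E)-5-methyldeca-1,4-dien-8-yn-1-yl]-4,4,5,5-tetramethyl-1,3,2-dioxaborolane | CC1(C)OB(/C=C/C/C=C(\C)CCC#CC)OC1(C)C | intermediate
21 | 2-[(2E,5E)-6-methylundeca-2,5-dien-9-yn-1-yl]-4,4,5,5-tetramethyl-1,3,2-dioxaborolane | CC1(C)OB(C/C=C/C/C=C(\C)CCC#CC)OC1(C)C | intermediate
22 | O-pinacolboryl ether of 23 (not isolated) | C=C[C@@H](C/C=C(C)/CCC#CC)[C@@H](OB1OC(C)(C)C(C)(C)O1)C[C@@](C)(O[Si](CC)(CC)CC)C1(O[Si](C)(C)C)CC1 | intermediate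
23 | (3R,4S,6R)-3-[(2E)-3-methyloct-2-en-6-yn-1-yl]-6-(triethylsilyloxy)-6-[1-(trimethylsilyloxy)cyclopropyl]hept-1-en-4-ol | C=C[C@@H](C/C=C(C)/CCC#CC)[C@@H](O)C[C@@](C)(O[Si](CC)(CC)CC)C1(O[Si](C)(C)C)CC1 | intermediate
24 | B-alkyl-9-BBN adduct of 23, boron on C16 (not isolated) | B1(CC[C@@H](C/C=C(C)/CCC#CC)[C@@H](O)C[C@@](C)(O[Si](CC)(CC)CC)C3(O[Si](C)(C)C)CC3)C2CCCC1CCC2 | intermediate
25 | (3R,4S,6R)-3-[(2E)-3-methyloct-2-en-6-yn-1-yl]-6-(triethylsilyloxy)-6-[1-(trimethylsilyloxy)cyclopropyl]heptane-1,4-diol | OCC[C@@H](C/C=C(C)/CCC#CC)[C@@H](O)C[C@@](C)(O[Si](CC)(CC)CC)C1(O[Si](C)(C)C)CC1 | intermediate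
26 | C8 alkenylzirconocene chloride of 25, both hydroxyls as zirconocene alkoxides (not isolated) | Cl[Zr](C1C=CC=C1)(C1C=CC=C1)OCC[C@@H](C/C=C(C)/CC/C=C(\C)[Zr](Cl)(C1C=CC=C1)C1C=CC=C1)[C@@H](O[Zr](Cl)(C1C=CC=C1)C1C=CC=C1)C[C@@](C)(O[Si](CC)(CC)CC)C1(O[Si](C)(C)C)CC1 | intermediate
27 | (3R,4S,6R)-3-[(2E,6E)-7-iodo-3-methylocta-2,6-dien-1-yl]-6-(triethylsilyloxy)-6-[1-(trimethylsilyloxy)cyclopropyl]heptane-1,4-diol | OCC[C@@H](C/C=C(C)/CC/C=C(\C)I)[C@@H](O)C[C@@](C)(O[Si](CC)(CC)CC)C1(O[Si](C)(C)C)CC1 | intermediate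
28 | lactol of 27 (2-hydroxyoxolane, not isolated) | OC1C[C@@H](C/C=C(C)/CC/C=C(\C)I)[C@H](C[C@@](C)(O[Si](CC)(CC)CC)C2(O[Si](C)(C)C)CC2)O1 | intermediate
29 | (4R,5S)-4-[(2E,6E)-7-iodo-3-methylocta-2,6-dien-1-yl]-5-{(2R)-2-(triethylsilyloxy)-2-[1-(trimethylsilyloxy)cyclopropyl]propyl}oxolan-2-one | O=C1C[C@@H](C/C=C(C)/CC/C=C(\C)I)[C@H](C[C@@](C)(O[Si](CC)(CC)CC)C2(O[Si](C)(C)C)CC2)O1 | intermediate
30 | (4R,5S)-5-[(2R)-2-(1-hydroxycyclopropyl)-2-(triethylsilyloxy)propyl]-4-[(2E,6E)-7-iodo-3-methylocta-2,6-dien-1-yl]oxolan-2-one | O=C1C[C@@H](C/C=C(C)/CC/C=C(\C)I)[C@H](C[C@@](C)(O[Si](CC)(CC)CC)C2(O)CC2)O1 | intermediate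
31 | (1R,12R,14S)-11-oxo-12-(triethylsilyloxy)cembra-3E,7E-dien-16,14-olide | C1C(=O)O[C@H]2C[C@@](C)(O[Si](CC)(CC)CC)C(=O)CC/C(C)=C/CC/C(C)=C/C[C@H]12 | intermediate
32 | (1R,11S,12R,14S)-11-hydroxy-12-(triethylsilyloxy)cembra-3E,7E-dien-16,14-olide | C1C(=O)O[C@H]2C[C@@](C)(O[Si](CC)(CC)CC)[C@@H](O)CC/C(C)=C/CC/C(C)=C/C[C@H]12 | intermediate
33 | (1R,11S,12R,14S)-11-(methanesulfonyloxy)-12-(triethylsilyloxy)cembra-3E,7E-dien-16,14-olide | C1C(=O)O[C@H]2C[C@@](C)(O[Si](CC)(CC)CC)[C@@H](OS(C)(=O)=O)CC/C(C)=C/CC/C(C)=C/C[C@H]12 | intermediate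
34 | (1R,11R,12R,14S)-11,12-epoxycembra-3E,7E-dien-16,14-olide | C1C(=O)O[C@H]2C[C@@]3(C)O[C@@H]3CC/C(C)=C/CC/C(C)=C/C[C@H]12 | intermediate
35 | 15-(dimethylaminomethyl) derivative of 34, substituent trans to C2 (Mannich base, not isolated) | CN(C)C[C@H]1C(=O)O[C@H]2C[C@@]3(C)O[C@@H]3CC/C(C)=C/CC/C(C)=C/C[C@H]12 | intermediate
36 | trimethylammonium iodide of 35 (methiodide, not isolated) | C[N+](C)(C)C[C@H]1C(=O)O[C@H]2C[C@@]3(C)O[C@@H]3CC/C(C)=C/CC/C(C)=C/C[C@H]12.[I-] | intermediate
37 | (1R,11R,12R,14S)-11,12-epoxycembra-3E,7E,15(17)-trien-16,14-olide | C=C1C(=O)O[C@H]2C[C@@]3(C)O[C@@H]3CC/C(C)=C/CC/C(C)=C/C[C@H]12 | intermediate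
38 | (1R,11S,12R,14S)-11-chloro-12-hydroxycembra-3E,7E,15(17)-trien-16,14-olide (CNP0247658.1) | C=C1C(=O)O[C@H]2C[C@@](C)(O)[C@@H](Cl)CC/C(C)=C/CC/C(C)=C/C[C@H]12 | target

**Totals and risks**

Total step count: 26. Longest linear sequence: 19 steps (steps 8–15, then 16–26, from methyl acetoacetate); the lactic acid branch is 18 steps (steps 1–7, then 16–26).

Step 21 (key step). The palladium homoenolate may lose a β-hydride from C10 faster than it reductively eliminates, intermolecular coupling may outrun ring closure and give oligomers, or the base may open the cyclopropanol protolytically to the ethyl ketone before palladium captures it. The fallback closes the same C8–C9 bond by a B-alkyl Suzuki–Miyaura macrocyclisation, a known ring-closing mode. It sets out from 29: FeCl3 in DMF at 0 °C should open the silyloxycyclopropane to the β-chloro ketone F1; Et3N eliminates HCl to give the vinyl ketone F2; reduction with (R)-2-methyl-CBS-oxazaborolidine and catecholborane gives the (11S)-allylic alcohol F3; 9-BBN hydroborates the vinyl group to the C9 alkylborane F4 (not isolated); and Pd(dppf)Cl2, AsPh3 and Cs2CO3 in DMF/THF/H2O at high dilution couple C9 with the C8 alkenyl iodide. The fallback comes back to the route at 32.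

Step 26. Once the epoxide is acid-activated, chloride may attack the tertiary C12 instead of C11, or the C7=C8 olefin may capture the developing positive charge across the ring. The fallback introduces chlorine by direct invertive displacement and never passes through the epoxide. It sets out from 31: reduction with the (S)-oxazaborolidine and catecholborane gives the (11R)-alcohol F5; Tf2O and 2,6-lutidine at −78 °C give the triflate F6 (not isolated), which n-Bu4NCl displaces with inversion to the (11S)-chloride F7, the TES ether preventing participation of the C12 oxygen; methylenation under the conditions of step 25 gives the α-methylene lactone F8, which cannot close to an epoxide because C12 is still silylated; HF·pyridine then removes the TES group without base. The fallback comes back to the route at 38.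

Step 22. The reduction of the hindered macrocyclic α-silyloxy ketone may be sluggish, or the ring conformation may override catalyst control and give poor facial selectivity. The fallback replaces reagent control by chelation control. It sets out from 31: HF·pyridine gives the α-hydroxy ketone F9; Zn(BH4)2 in Et2O at −20 °C chelates the ketone and the C12 hydroxyl and should deliver hydride from the methyl-flanked face to give the (11S,12R)-diol F10; MeSO2Cl and Et3N sulfonylate only the secondary hydroxyl to give the hydroxy mesylate F11; K2CO3 in MeOH at 0 °C closes the epoxide. The fallback comes back to the route at 34.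

**Further compounds**

F1 | step 21 | (4R,5S)-5-[(2R)-5-chloro-2-methyl-3-oxo-2-(triethylsilyloxy)pentyl]-4-[(2E,6E)-7-iodo-3-methylocta-2,6-dien-1-yl]oxolan-2-one | O=C1C[C@@H](C/C=C(C)/CC/C=C(\C)I)[C@H](C[C@@](C)(O[Si](CC)(CC)CC)C(=O)CCCl)O1
F2 | step 21 | (4R,5S)-4-[(2E,6E)-7-iodo-3-methylocta-2,6-dien-1-yl]-5-[(2R)-2-methyl-3-oxo-2-(triethylsilyloxy)pent-4-en-1-yl]oxolan-2-one | O=C1C[C@@H](C/C=C(C)/CC/C=C(\C)I)[C@H](C[C@@](C)(O[Si](CC)(CC)CC)C(=O)C=C)O1
F3 | step 21 | (4R,5S)-5-[(2R,3S)-3-hydroxy-2-methyl-2-(triethylsilyloxy)pent-4-en-1-yl]-4-[(2E,6E)-7-iodo-3-methylocta-2,6-dien-1-yl]oxolan-2-one | O=C1C[C@@H](C/C=C(C)/CC/C=C(\C)I)[C@H](C[C@@](C)(O[Si](CC)(CC)CC)[C@@H](O)C=C)O1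
F4 | step 21 | B-alkyl-9-BBN adduct of F3, boron on C9 | O=C1C[C@@H](C/C=C(C)/CC/C=C(\C)I)[C@H](C[C@@](C)(O[Si](CC)(CC)CC)[C@@H](O)CCB3C4CCCC3CCC4)O1
F5 | step 26 | (1R,11R,12R,14S)-11-hydroxy-12-(triethylsilyloxy)cembra-3E,7E-dien-16,14-olide | C1C(=O)O[C@H]2C[C@@](C)(O[Si](CC)(CC)CC)[C@H](O)CC/C(C)=C/CC/C(C)=C/C[C@H]12
F6 | step 26 | 11-O-trifluoromethanesulfonate of F5 | C1C(=O)O[C@H]2C[C@@](C)(O[Si](CC)(CC)CC)[C@H](OS(=O)(=O)C(F)(F)F)CC/C(C)=C/CC/C(C)=C/C[C@H]12
F7 | step 26 | (1R,11S,12R,14S)-11-chloro-12-(triethylsilyloxy)cembra-3E,7E-dien-16,14-olide | C1C(=O)O[C@H]2C[C@@](C)(O[Si](CC)(CC)CC)[C@@H](Cl)CC/C(C)=C/CC/C(C)=C/C[C@H]12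
F8 | step 26 | (1R,11S,12R,14S)-11-chloro-12-(triethylsilyloxy)cembra-3E,7E,15(17)-trien-16,14-olide | C=C1C(=O)O[C@H]2C[C@@](C)(O[Si](CC)(CC)CC)[C@@H](Cl)CC/C(C)=C/CC/C(C)=C/C[C@H]12
F9 | step 22 | (1R,12R,14S)-12-hydroxy-11-oxocembra-3E,7E-dien-16,14-olide | C1C(=O)O[C@H]2C[C@@](C)(O)C(=O)CC/C(C)=C/CC/C(C)=C/C[C@H]12
F10 | step 22 | (1R,11S,12R,14S)-11,12-dihydroxycembra-3E,7E-dien-16,14-olide | C1C(=O)O[C@H]2C[C@@](C)(O)[C@@H](O)CC/C(C)=C/CC/C(C)=C/C[C@H]12
F11 | step 22 | 11-O-methanesulfonate of F10 | C1C(=O)O[C@H]2C[C@@](C)(O)[C@@H](OS(C)(=O)=O)CC/C(C)=C/CC/C(C)=C/C[C@H]12
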